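## Structural features

The target is a trans-fused bicyclo[5.3.0]decane (hydroazulene). A cyclopentane (ring A: C2, C3, C4, C5, C6) shares the C2–C6 bond with a cycloheptane (ring B: C1, C2, C6, C7, C8, C9, C10). In the locants used throughout, C1 carries the isopropyl group, C4 the ring-A methyl, C8 a methyl carbinol and C10 the 4-hydroxybenzoate; an epoxide oxygen bridges C4 and C5. There are seven stereocentres (1S,2R,4R,5S,6S,8R,10S): C10, C1, C2, C6, C5 and C4 are contiguous, whereas C8 is insulated by the C7 and C9 methylenes and stands 1,3 to both C6 and C10. With the face of H-2 called β, the isopropyl group, the 8-hydroxyl and the epoxide oxygen are β, while H-1, H-6, the C8 methyl and the ester oxygen are α. Ring B therefore carries a trans fusion, an equatorial isopropyl group and an anti-1,3-diol pattern (C8/C10). The fragile groups are the acid-labile trisubstituted epoxide, the aryl ester beside a free phenol and, at the ketone oxidation level, the β-hydroxy ketone C8(OH)–C9–C10(=O), which is open to retro-aldol cleavage and elimination. The real difficulty is a seven-membered ring with a remote quaternary carbinol, together with a regiodefined, face-defined oxidised methylcyclopentene. The key step uses the fact that deleting C9 contracts ring B to a cyclohexene (C1, C2, C6, C7, C8, C10) whose C8=C10 enol ether is the retron of a [4+2] cycloaddition of a 2-silyloxydiene with cyclopent-2-enone; C9 is then inserted across that same enol ether.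

## Logic of the disconnections

27 is traced to 26 by cutting the phenolic O–acetyl bond. The free phenol would self-condense during acylation and bind the oxidation catalyst, so it is carried masked. The forward step must spare the C10 benzoate and the epoxide, which basic methanolysis of an aryl acetate does.

26 is traced to 25 by cutting both C–O bonds of the C4–C5 epoxide. The epoxide is the most fragile group and is therefore made last but one. This removes two stereocentres. The forward step must deliver oxygen to the β face, for which the β-hydroxyl on C8 is available as a directing group.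

25 is traced to 23 and 24 by cutting the ester C–O bond at C10. The forward step must acylate the secondary hydroxyl in the presence of the tertiary one, which is a large intrinsic rate difference.

23 is traced through 22, 21 and 19 to 15. The bonds cut are C5–H (from C5–OTf), the third C–H of the C4 methyl (from C4=CH2) and C4–CH2 itself. The C5 ketone is what the cycloaddition supplies and is needed earlier for the C6 equilibration. A simple 4-methyl-5-ketone would have to be enolised selectively towards C4 and not C6, two methines, which cannot be relied on. The exocyclic methylene route fixes the regiochemistry by connectivity. The demand on the forward steps is kinetic enolisation of 15 at the C4 methylene and protection of both hydroxyls.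

15 is traced through 14 to 13 by removing the silyl groups and cutting the C10–H bond. The anti-1,3-diol is the signature of hydroxyl-directed reduction of a β-hydroxy ketone. The forward step must reduce C10 and not C5, and deliver hydride on the face of the C8 hydroxyl.

13 is traced through 12 and 11 to 10. The C8–O bond (with a transient C9–O bond) is cut, and C1 and C6 are returned to their kinetic configurations. The enone is the direct product of ring expansion. Oxygenation is placed before equilibration because cis-fused 10 has a clear convex face. The forward steps need β-face attack on the enone and a thermodynamic preference for trans fusion and equatorial isopropyl.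

10 is traced through 8 to 7 by excising C9 (bonds C8–C9 and C9–C10) and rejoining C8–C10. The medium ring becomes a cyclohexene. The forward steps need an enol silane defined at C8=C10 only, and cleavage of the internal cyclopropane bond.

7 is traced to 5 and 6 by cutting C1–C2 and C6–C7. A bicyclic compound with three stereocentres becomes two achiral components, and only C2 has to be set absolutely. The forward step needs C1 of the diene to bond to the β-carbon of the enone, and it needs enantioface control.

5 is traced through 4 and 3 to 1 and 2 by cutting the O–Si bond, adjusting the oxidation level, and cutting the bond between the carbinol carbon and the isopropenyl group. The only demand is (Z)-selective enol silylation.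

## Other disconnections considered

Alternative 1: The cut is the C1–C10 bond of ring B. In the forward direction Me2AlCl activates the C10 aldehyde of A1, a cyclopentanone whose C2 carries a 2-methylprop-1-enyl group and whose C6 carries the C7–C10 chain with the silylated C8 carbinol. The alkene attacks through C1 with transfer of an allylic methyl hydrogen (carbonyl-ene reaction) and closes the seven-membered ring to A2, which has a free C10 hydroxyl and a C1 isopropenyl group.
- In its favour: one step closes ring B and sets C1 and C10 together, the C10 hydroxyl emerges ready for aroylation, and the C8 carbinol and C4 methyl are already present. On these points it is the better plan, since the chosen route needs a separate equilibration (step 8) and a separate C10 reduction (step 10).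
- Against it here: the ene closure has to form a seven-membered ring, where the ordered chair-like transition state of the six-ring case is less well defined, so the C1/C10 outcome is harder to predict. The Lewis acid also meets a β-silyloxy aldehyde that can eliminate. A1 requires C2, C6 and the remote C8 carbinol to be set independently. The C5 ketone of A2 is flanked by two methines, so the C4=C5 alkene is harder to place than from 15.
- Comparison: in mechanism the two are equally well founded, both being Lewis-acid-activated pericyclic steps. In structure the chosen plan reaches the medium ring from a six-membered ring with one absolute stereocentre. In step count the alternative has the shorter endgame but a longer front end, so no overall saving is expected.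

Alternative 2: The cut is the C2–C3 bond of ring A. FeCl3 activates the cross-conjugated dienone A3 (cycloheptenyl C2=C6, C5 ketone, silylated propenyl C4=C3). Conrotatory 4π closure forms C2–C3, and loss of silicon fixes the double bond at C3=C4 in the 2-methylcyclopentenone A4.
- In its favour: the ring-A methyl and a regiodefined unsaturation arrive together, and a reductive 1,3-transposition of the enone would move the alkene to C4=C5 in two steps. This is the better answer to the ring-A problem, which costs the chosen route steps 11 to 15. C1, C8 and C10 would already be in place.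
- Against it here: the difficulty is moved and not removed, because A3 is a cycloheptene with three stereocentres including the remote quaternary carbinol. The sense of conrotation relative to the C1 isopropyl group decides C2, protonation decides C6, and a cis fusion is the expected bias. Base correction of C6 in A4 is hazardous because the γ-hydrogen of the enone is H-2. The tertiary silyl ether meets stoichiometric FeCl3.
- Comparison: both key steps are pericyclic closures under Lewis acid control, but the chosen one joins two simple achiral components under catalyst control, whereas this one is substrate-controlled on an advanced intermediate. Step economy is equal or better for the alternative after the key step and worse before it.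

Alternative 3: The cuts are C9–C10 and O–C8. NaOCl oxidises the aldoxime A5 to the nitrile oxide A6. Its carbon (C10) adds to the terminal alkene carbon (C9) and its oxygen to C8, closing the seven-membered carbocycle and the isoxazoline together in A7.
- In its favour: two bonds, ring B and C8 are made in one step, the oxygen goes to the more substituted alkene carbon as the dipole also prefers, and the isoxazoline masks the retro-aldol-prone β-hydroxy ketone until N–O cleavage with Mo(CO)6. On atom economy and on protection of the C8/C10 array it is the better plan. Its later logic (directed anti reduction, as for 13 to 14) is equal to the chosen one.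
- Against it here: with a four-atom tether the competing mode (C10 to C8, a six-membered ring with a fused isoxazoline) is the usual one, while the required mode puts the C=N bond at a bridgehead of a bicyclo[4.2.1] framework. C8 depends only on the conformation of a side chain anchored at C6. A5 needs the C1/C2/C6 triad and C4 to be made separately. The C5 ketone again has two methine neighbours.
- Comparison: both key steps are concerted cycloadditions, the chosen one intermolecular with catalyst-set absolute configuration, this one intramolecular with substrate-set relative configuration and a regiochemical bias working against it. The chosen plan is longer after its key step and shorter before it.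

Key step: step 4

Assumption: the (R)-prolinol-derived catalyst is taken to expose the C2-Re/C6-Re face of 6 (enone bound at boron with C6–H towards the ring oxygen, one face covered by an aryl group of the catalyst); if the sense proves opposite, the (S)-catalyst is used with no other change.

## Steps

Step 1
Reactants: 1 isovaleraldehyde (3-methylbutanal); 2 isopropenylmagnesium bromide
Product: 3 (±)-2,5-dimethylhex-1-en-3-ol
Conditions: THF, 0 °C; aq. NH4Cl
Reagents that add atoms: none
Why: Grignard 1,2-addition of an alkenylmagnesium halide to an unhindered aldehyde; the carbinol centre is oxidised in step 2, so its configuration is irrelevant.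

Step 2
Reactants: 3 (±)-2,5-dimethylhex-1-en-3-ol
Product: 4 2,5-dimethylhex-1-en-3-one
Conditions: Dess–Martin periodinane, NaHCO3, CH2Cl2, 0 °C → rt
Reagents that add atoms: none
Why: Dess–Martin oxidation of a secondary allylic alcohol under buffered, non-basic conditions that should not polymerise the volatile isopropenyl ketone, which is used at once.

Step 3
Reactants: 4 2,5-dimethylhex-1-en-3-one
Product: 5 (Z)-3-(tert-butyldimethylsilyloxy)-2,5-dimethylhexa-1,3-diene
Conditions: TBSOTf, Et3N, CH2Cl2, 0 °C
Reagents that add atoms: tert-butyldimethylsilyl trifluoromethanesulfonate CC(C)(C)[Si](C)(C)OS(=O)(=O)C(F)(F)F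
Why: Soft enolisation and O-silylation; only the CH2 next to the carbonyl is acidic, and amine/silyl triflate enolisation places the isopropyl group cis to oxygen (Z), that is, on the outside of the s-cis diene.

Step 4
Reactants: 5 (Z)-3-(tert-butyldimethylsilyloxy)-2,5-dimethylhexa-1,3-diene; 6 cyclopent-2-en-1-one
Product: 7 (3aS,4R,7aR)-5-(tert-butyldimethylsilyloxy)-6-methyl-4-(propan-2-yl)-2,3,3a,4,7,7a-hexahydro-1H-inden-1-one (cis-fused endo adduct; text locants 1R,2S,6R; H-1, H-2 and H-6 all β)
Conditions: (R)-3,3-diphenyl-1-(o-tolyl)tetrahydro-1H,3H-pyrrolo[1,2-c][1,3,2]oxazaborole·HNTf2 (20 mol %), CH2Cl2, −78 → −40 °C; Et3N quench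
Reagents that add atoms: none
Why: The protonated oxazaborolidine binds the carbonyl oxygen of 6 at boron, lowers the LUMO of the enone and covers one face of the C2=C6 bond with an aryl group. 5 reacts through its s-cis conformer in a concerted, asynchronous [4+2] cycloaddition in which the C1–C2 bond is the more advanced; the closest known reaction type is the oxazaborolidinium-catalysed enantioselective Diels–Alder reaction of 2-silyloxy-1,3-dienes with cyclic enones. The six-membered ring C1–C2–C6–C7–C8–C10 is closed by the cycloaddition itself, both σ bonds forming suprafacially on diene and dienophile, so there is no separate cyclisation event. C2 is set by the catalyst, which leaves only the C2-Re/C6-Re face open. C6 follows from C2 because addition across the ring alkene is suprafacial (cis fusion). C1 is set by the (Z)-enol ether geometry together with the endo transition state, which puts H-1 cis to H-2. The required regiochemistry (C1 to the enone β-carbon C2) is secured by the silyloxy group on C10, which makes C1 the most nucleophilic diene terminus and outweighs the C8 methyl; only the enantioface selectivity at C2 has to be high, since C1 and C6 are re-set in step 8.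

Step 5
Reactants: 7 cis-fused hydrindanone enol silane
Product: 8 cis-fused silyloxycyclopropane: 7 with a CH2 (C9) bridging C8 and C10 on the β face (text locants 1R,2S,6R,8S,10R)
Conditions: Et2Zn, CH2I2, CH2Cl2, 0 °C → rt
Reagents that add atoms: diiodomethane ICI
Why: Simmons–Smith cyclopropanation; the electron-rich tetrasubstituted enol ether is the only reactive alkene and the ketone is inert to the zinc carbenoid. The methylene is expected on the convex β face, but both new centres are destroyed in step 6.

Step 6
Reactants: 8 cis-fused silyloxycyclopropane
Product: 10 (1R,2R,6R)-8-methyl-1-(propan-2-yl)bicyclo[5.3.0]dec-8-ene-5,10-dione (cis-fused; text locants), via β-chloro ketone 9 (not isolated)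
Conditions: FeCl3, DMF, 0 °C → rt; then NaOAc, MeOH, 60 °C
Reagents that add atoms: none
Why: FeCl3-mediated oxidative ring expansion of a silyloxycyclopropane: one-electron oxidation gives an oxygen radical that cleaves the internal C8–C10 bond to the tertiary C8 radical, which takes chlorine from FeCl3; NaOAc then removes HCl (E1cB) to give the conjugated enone. C2 has no acidic hydrogen and is untouched.

Step 7
Reactants: 10 cis-fused ene-dione
Product: 11 (1R,2R,6R,8R,9R)-8,9-epoxy-8-methyl-1-(propan-2-yl)bicyclo[5.3.0]decane-5,10-dione (cis-fused; epoxide oxygen β)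
Conditions: 30% H2O2, NaOH (0.3 equiv), MeOH, 0 °C
Reagents that add atoms: hydrogen peroxide OO
Why: Weitz–Scheffer nucleophilic epoxidation: hydroperoxide adds to C8 and the enolate closes on the same face. In cis-fused 10, ring A and the isopropyl group lie under the α face, so attack on the convex β face should place the C8 oxygen β as required; the isolated cyclopentanone is not expected to react at 0 °C.

Step 8
Reactants: 11 cis-fused epoxy-dione
Product: 12 (1S,2R,6S,8R,9R)-8,9-epoxy-8-methyl-1-(propan-2-yl)bicyclo[5.3.0]decane-5,10-dione (trans-fused; isopropyl β, H-1 and H-6 α)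
Conditions: DBU, toluene, rt → 40 °C
Reagents that add atoms: none
Why: Base-mediated epimerisation of two ketone α-centres through their enolates (C1 through the C10 ketone, which can enolise only towards C1; C6 through the C5 ketone). The trans fusion with an equatorial β-isopropyl group, free of a syn-axial contact with H-6, is expected to be the thermodynamic minimum; C2 and C8 are not enolisable.

Step 9
Reactants: 12 trans-fused epoxy-dione
Product: 13 (1S,2R,6S,8R)-8-hydroxy-8-methyl-1-(propan-2-yl)bicyclo[5.3.0]decane-5,10-dione
Conditions: SmI2 (2.2 equiv), THF/MeOH, −78 °C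
Reagents that add atoms: none
Why: SmI2 reduction of an α,β-epoxy ketone: electron transfer to the C10 carbonyl and cleavage of the C9–O bond give a samarium enolate that MeOH protonates. The C8–O bond is not broken, so C8 keeps its configuration, and the isolated C5 ketone is not reduced at −78 °C without additives.

Step 10
Reactants: 13 β-hydroxy dione
Product: 14 (1S,2S,6S,8R,10S)-8,10-dihydroxy-8-methyl-1-(propan-2-yl)bicyclo[5.3.0]decan-5-one (8-OH β, 10-OH α)
Conditions: Me4NBH(OAc)3, MeCN/AcOH (1:1), −30 °C
Reagents that add atoms: none
Why: Evans–Saksena reduction: the C8 hydroxyl exchanges onto boron and delivers hydride through a six-membered transition state to the β face of C10, giving the anti-1,3-diol with the 10-hydroxyl trans to the isopropyl group. The reagent reduces only ketones it can reach in this way, so C5, which would need a seven-membered delivery, is expected to remain.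

Step 11
Reactants: 14 diol ketone
Product: 15 (1S,2S,6S,8R,10S)-8-methyl-1-(propan-2-yl)-8,10-bis(triethylsilyloxy)bicyclo[5.3.0]decan-5-one
Conditions: TESOTf, 2,6-lutidine, CH2Cl2, −78 → 0 °C
Reagents that add atoms: triethylsilyl trifluoromethanesulfonate CC[Si](CC)(CC)OS(=O)(=O)C(F)(F)F
Why: Silyl triflate silylation of a secondary and a tertiary alcohol with a hindered pyridine base; both hydroxyls must be masked for the enolate and hydride chemistry of steps 12 and 13.

Step 12
Reactants: 15 bis(triethylsilyl) ether ketone
Product: 19 (1S,2S,6S,8R,10S)-8-methyl-4-methylidene-1-(propan-2-yl)-8,10-bis(triethylsilyloxy)bicyclo[5.3.0]decan-5-one, via lithium enolate 16 (not isolated), via Mannich base 17 (not isolated), via ammonium iodide 18 (not isolated)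
Conditions: LiN(i-Pr)2, THF, −78 °C; CH2=NMe2+ I−, −78 °C → rt; then MeI, CH2Cl2, rt; then DBU, rt
Reagents that add atoms: N,N-dimethylmethyleneiminium iodide (Eschenmoser's salt) C=[N+](C)C.[I-]
Why: Kinetic deprotonation removes a C4 methylene hydrogen in preference to the C6 methine; Mannich reaction of the enolate with Eschenmoser's salt, N-methylation and E1cB loss of trimethylamine give the exocyclic enone. C4 becomes sp2, so the configuration of 17 and 18 at C4 is irrelevant.

Step 13
Reactants: 19 α-methylene ketone
Product: 21 (1S,2S,6S,8R,10S)-4,8-dimethyl-1-(propan-2-yl)-8,10-bis(triethylsilyloxy)bicyclo[5.3.0]dec-4-en-5-yl trifluoromethanesulfonate, via lithium enolate 20 (not isolated)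
Conditions: LiBH(s-Bu)3 (L-Selectride), THF, −78 °C; then PhNTf2, −78 → 0 °C
Reagents that add atoms: N-phenylbis(trifluoromethanesulfonimide) O=S(=O)(N(c1ccccc1)S(=O)(=O)C(F)(F)F)C(F)(F)F
Why: Conjugate hydride addition of the hindered borohydride to the unsubstituted exocyclic methylene gives only the C4=C5 enolate, now bearing the C4 methyl, which PhNTf2 traps on oxygen. The position of the future double bond is thereby fixed without any choice between C4 and C6 enolisation.

Step 14
Reactants: 21 enol triflate
Product: 22 (1S,2R,6S,8R,10S)-4,8-dimethyl-1-(propan-2-yl)-8,10-bis(triethylsilyloxy)bicyclo[5.3.0]dec-4-ene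
Conditions: Pd(OAc)2 (5 mol %), PPh3, HCO2H, Bu3N, DMF, 60 °C
Reagents that add atoms: none
Why: Palladium-catalysed reduction of an enol triflate with formate as hydride source (oxidative addition, formate exchange, decarboxylation, reductive elimination); OTf is replaced by H without migration of the double bond.

Step 15
Reactants: 22 bis(triethylsilyl) ether alkene
Product: 23 (1S,2R,6S,8R,10S)-4,8-dimethyl-1-(propan-2-yl)bicyclo[5.3.0]dec-4-ene-8,10-diol
Conditions: Bu4NF, THF, rt → 45 °C
Reagents that add atoms: none
Why: Fluoride-mediated cleavage of both triethylsilyl ethers; the alkene and all stereocentres are inert to fluoride.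

Step 16
Reactants: 23 diol alkene; 24 4-acetoxybenzoyl chloride
Product: 25 (1S,2R,6S,8R,10S)-8-hydroxy-4,8-dimethyl-1-(propan-2-yl)bicyclo[5.3.0]dec-4-en-10-yl 4-acetoxybenzoate
Conditions: Et3N, DMAP (cat.), CH2Cl2, 0 °C → rt
Reagents that add atoms: none
Why: DMAP-catalysed acylation with an acid chloride; the secondary C10 hydroxyl reacts and the tertiary C8 hydroxyl does not. The phenol is carried as its acetate to prevent self-condensation of the acylating agent.

Step 17
Reactants: 25 acetoxybenzoate alkene
Product: 26 (1S,2R,4R,5S,6S,8R,10S)-4,5-epoxy-8-hydroxy-4,8-dimethyl-1-(propan-2-yl)bicyclo[5.3.0]decan-10-yl 4-acetoxybenzoate (epoxide oxygen β)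
Conditions: VO(acac)2 (5 mol %), t-BuOOH, CH2Cl2, 0 °C → rt
Reagents that add atoms: tert-butyl hydroperoxide CC(C)(C)OO
Why: Hydroxyl-directed epoxidation: the C8 alkoxide binds vanadium and delivers the peroxide oxygen to the β face of the C4=C5 bond (bishomoallylic relation through C7 and C6), which sets C4 and C5. The same hydroxyl cannot then open the epoxide, because backside attack at C5 would have to come from the α face.

Step 18
Reactants: 26 epoxy acetoxybenzoate
Product: 27 (1S,2R,4R,5S,6S,8R,10S)-4,5-epoxy-8-hydroxy-4,8-dimethyl-1-(propan-2-yl)bicyclo[5.3.0]decan-10-yl 4-hydroxybenzoate (target, CNP0245441.1)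
Conditions: K2CO3 (0.2 equiv), MeOH, 0 °C
Reagents that add atoms: none
Why: Base-catalysed methanolysis of an aryl acetate, which is far faster than that of the alkyl 4-hydroxybenzoate (further deactivated once the phenoxide forms); the epoxide is stable to mild base.

## Compound list

1 | isovaleraldehyde (3-methylbutanal) | CC(C)CC=O | starting material
2 | isopropenylmagnesium bromide | C=C(C)[Mg]Br | starting material
3 | (±)-2,5-dimethylhex-1-en-3-ol | CC(C)CC(O)C(C)=C | intermediate
4 | 2,5-dimethylhex-1-en-3-one | CC(C)CC(=O)C(C)=C | intermediate
5 | (Z)-3-(tert-butyldimethylsilyloxy)-2,5-dimethylhexa-1,3-diene | C=C(C)/C(O[Si](C)(C)C(C)(C)C)=C/C(C)C | intermediate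
6 | cyclopent-2-en-1-one | O=C1C=CCC1 | starting material
7 | (3aS,4R,7aR)-5-(tert-butyldimethylsilyloxy)-6-methyl-4-(propan-2-yl)-2,3,3a,4,7,7a-hexahydro-1H-inden-1-one | CC(C)[C@@H]1[C@@H]2CCC(=O)[C@@H]2CC(C)=C1O[Si](C)(C)C(C)(C)C | intermediate
8 | cis-fused silyloxycyclopropane (7 with C9H2 bridging C8 and C10 on the β face; 1R,2S,6R,8S,10R) | CC(C)[C@@H]1[C@@H]2CCC(=O)[C@@H]2C[C@@]3(C)C[C@@]13O[Si](C)(C)C(C)(C)C | intermediate
9 | (1R,2R,6R)-8-chloro-8-methyl-1-(propan-2-yl)bicyclo[5.3.0]decane-5,10-dione (C8 epimers) | CC(C)[C@@H]1[C@@H]2CCC(=O)[C@@H]2CC(C)(Cl)CC1=O | intermediate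
10 | (1R,2R,6R)-8-methyl-1-(propan-2-yl)bicyclo[5.3.0]dec-8-ene-5,10-dione | CC(C)[C@@H]1[C@@H]2CCC(=O)[C@@H]2CC(C)=CC1=O | intermediate
11 | (1R,2R,6R,8R,9R)-8,9-epoxy-8-methyl-1-(propan-2-yl)bicyclo[5.3.0]decane-5,10-dione | CC(C)[C@@H]1[C@@H]2CCC(=O)[C@@H]2C[C@@]3(C)O[C@H]3C1=O | intermediate
12 | (1S,2R,6S,8R,9R)-8,9-epoxy-8-methyl-1-(propan-2-yl)bicyclo[5.3.0]decane-5,10-dione | CC(C)[C@H]1[C@@H]2CCC(=O)[C@H]2C[C@@]3(C)O[C@H]3C1=O | intermediate
13 | (1S,2R,6S,8R)-8-hydroxy-8-methyl-1-(propan-2-yl)bicyclo[5.3.0]decane-5,10-dione | CC(C)[C@H]1[C@@H]2CCC(=O)[C@H]2C[C@@](C)(O)CC1=O | intermediate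
14 | (1S,2S,6S,8R,10S)-8,10-dihydroxy-8-methyl-1-(propan-2-yl)bicyclo[5.3.0]decan-5-one | CC(C)[C@H]1[C@@H]2CCC(=O)[C@H]2C[C@@](C)(O)C[C@@H]1O | intermediate
15 | (1S,2S,6S,8R,10S)-8-methyl-1-(propan-2-yl)-8,10-bis(triethylsilyloxy)bicyclo[5.3.0]decan-5-one | CC(C)[C@H]1[C@@H]2CCC(=O)[C@H]2C[C@@](C)(O[Si](CC)(CC)CC)C[C@@H]1O[Si](CC)(CC)CC | intermediate
16 | lithium C4=C5 enolate of 15 | CC(C)[C@H]1[C@@H]2CC=C(O[Li])[C@H]2C[C@@](C)(O[Si](CC)(CC)CC)C[C@@H]1O[Si](CC)(CC)CC | intermediate
17 | 4-[(dimethylamino)methyl] derivative of 15 (Mannich base, C4 epimers) | CC(C)[C@H]1[C@@H]2CC(CN(C)C)C(=O)[C@H]2C[C@@](C)(O[Si](CC)(CC)CC)C[C@@H]1O[Si](CC)(CC)CC | intermediate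
18 | 4-[(trimethylammonio)methyl] derivative of 15, iodide (C4 epimers) | CC(C)[C@H]1[C@@H]2CC(C[N+](C)(C)C)C(=O)[C@H]2C[C@@](C)(O[Si](CC)(CC)CC)C[C@@H]1O[Si](CC)(CC)CC.[I-] | intermediate
19 | (1S,2S,6S,8R,10S)-8-methyl-4-methylidene-1-(propan-2-yl)-8,10-bis(triethylsilyloxy)bicyclo[5.3.0]decan-5-one | CC(C)[C@H]1[C@@H]2CC(=C)C(=O)[C@H]2C[C@@](C)(O[Si](CC)(CC)CC)C[C@@H]1O[Si](CC)(CC)CC | intermediate
20 | lithium 4-methyl C4=C5 enolate from conjugate reduction of 19 | CC(C)[C@H]1[C@@H]2CC(C)=C(O[Li])[C@H]2C[C@@](C)(O[Si](CC)(CC)CC)C[C@@H]1O[Si](CC)(CC)CC | intermediate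
21 | (1S,2S,6S,8R,10S)-4,8-dimethyl-1-(propan-2-yl)-8,10-bis(triethylsilyloxy)bicyclo[5.3.0]dec-4-en-5-yl trifluoromethanesulfonate | CC(C)[C@H]1[C@@H]2CC(C)=C(OS(=O)(=O)C(F)(F)F)[C@H]2C[C@@](C)(O[Si](CC)(CC)CC)C[C@@H]1O[Si](CC)(CC)CC | intermediate
22 | (1S,2R,6S,8R,10S)-4,8-dimethyl-1-(propan-2-yl)-8,10-bis(triethylsilyloxy)bicyclo[5.3.0]dec-4-ene | CC(C)[C@H]1[C@@H]2CC(C)=C[C@H]2C[C@@](C)(O[Si](CC)(CC)CC)C[C@@H]1O[Si](CC)(CC)CC | intermediate
23 | (1S,2R,6S,8R,10S)-4,8-dimethyl-1-(propan-2-yl)bicyclo[5.3.0]dec-4-ene-8,10-diol | CC(C)[C@H]1[C@@H]2CC(C)=C[C@H]2C[C@@](C)(O)C[C@@H]1O | intermediate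
24 | 4-acetoxybenzoyl chloride | CC(=O)Oc1ccc(cc1)C(Cl)=O | starting material
25 | (1S,2R,6S,8R,10S)-8-hydroxy-4,8-dimethyl-1-(propan-2-yl)bicyclo[5.3.0]dec-4-en-10-yl 4-acetoxybenzoate | CC(C)[C@H]1[C@@H]2CC(C)=C[C@H]2C[C@@](C)(O)C[C@@H]1OC(=O)c1ccc(OC(C)=O)cc1 | intermediate
26 | (1S,2R,4R,5S,6S,8R,10S)-4,5-epoxy-8-hydroxy-4,8-dimethyl-1-(propan-2-yl)bicyclo[5.3.0]decan-10-yl 4-acetoxybenzoate | CC(C)[C@H]1[C@@H]2C[C@@]3(C)O[C@H]3[C@H]2C[C@@](C)(O)C[C@@H]1OC(=O)c1ccc(OC(C)=O)cc1 | intermediate
27 | (1S,2R,4R,5S,6S,8R,10S)-4,5-epoxy-8-hydroxy-4,8-dimethyl-1-(propan-2-yl)bicyclo[5.3.0]decan-10-yl 4-hydroxybenzoate | CC(C)[C@H]1[C@@H]2C[C@@]3(C)O[C@H]3[C@H]2C[C@@](C)(O)C[C@@H]1OC(=O)c1ccc(O)cc1 | target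

## Step count and least certain steps

Total step count: 18. Longest linear sequence: 18 steps (1 to 27), with 2, 6 and 24 entering as purchased reagents.

**Step 4 (key step).** The hindered isopropyl-bearing terminus C1 may add too slowly to the weakly reactive enone. The strongly acidic catalyst would then protodesilylate the diene, or a stepwise Mukaiyama–Michael addition would occur without ring closure, and enantioface discrimination could erode.
- Fallback: from 5, the dienophile is changed to a doubly activated, two-point-binding one.
- Commercial allyl 2-oxocyclopentane-1-carboxylate is selenenylated (PhSeCl, pyridine) to allyl 2-oxo-1-(phenylselanyl)cyclopentane-1-carboxylate F1.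
- Oxidation (H2O2) and selenoxide elimination give allyl 5-oxocyclopent-1-ene-1-carboxylate F2, which is used at once.
- Cycloaddition with 5 under Cu(OTf)2 and a C2-symmetric bis(oxazoline) ligand, its enantiomer chosen for the same C2 face, should give the angular allyl ester adduct F3.
- Deallylative decarboxylation (Pd(PPh3)4, HCO2H, Et3N) and convex-face protonation of the enol return the route at 7.

**Step 6.** The oxidative opening may be slow with the robust tert-butyldimethylsilyl ether, may cleave the external C9–C10 bond in competition, or may over-oxidise the tertiary radical to mixtures of olefin isomers.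
- Fallback: from 7, the one-carbon insertion is done by an electrocyclic route instead of a radical one.
- Dibromocarbene from PhHgCBr3 (benzene, 80 °C, neutral, so the C5 ketone is not enolised) should give the dibromocyclopropane F4.
- On warming, F4 ionises and opens (disrotatory cyclopropyl-to-allyl opening with loss of the silyl group) to the 9-bromo enone F5.
- Pd(PPh3)4/Bu3SnH removes the vinylic bromine and returns the route at 10.

**Step 7.** Facial selectivity may be poor if hydroxide epimerises C6 before epoxidation and the trans-fused enone reacts with a weaker bias. Slow epoxidation of the β,β-disubstituted enone may also allow Baeyer–Villiger attack at C5.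
- Fallback: from 10, the C8 oxygen is installed under reagent control.
- Conjugate borylation (CuCl, a chiral bisphosphine chosen for the β face, NaOt-Bu, B2pin2, MeOH, THF) should give the β-boryl dione F6.
- DBU equilibrates C1 and C6 at this base-stable stage to the trans-fused boronate F7.
- NaBO3 oxidises the C–B bond with retention and returns the route at 13.

**Step 8.** Equilibration may stop at a mixture if the energy gap between the fusion isomers is small, and prolonged base may trigger a Favorskii-type rearrangement of the epoxy ketone.

**Step 17.** Delivery from the C8 hydroxyl may fail because the reach across ring B to the ring-A alkene is long, and oxidation would then follow steric preference and could go to the α face.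
- Fallback: from 25, an α-face electrophile is turned to advantage.
- NBS in aqueous THF should form the bromonium ion on the α face; water opens it at the tertiary C4 from the β face to give the bromohydrin F8 (4-OH β, 5-Br α).
- K2CO3 in MeOH then closes the β-epoxide with inversion at C5 and removes the aryl acetate in the same operation, returning the route at 27.

## Further compounds

F1 | step 4 | allyl 2-oxo-1-(phenylselanyl)cyclopentane-1-carboxylate (racemic) | O=C1CCCC1([Se]c1ccccc1)C(=O)OCC=C
F2 | step 4 | allyl 5-oxocyclopent-1-ene-1-carboxylate | O=C1CCC=C1C(=O)OCC=C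
F3 | step 4 | angular allyl ester adduct: 7 with CO2CH2CH=CH2 in place of H-6 | CC(C)[C@@H]1[C@@H]2CCC(=O)[C@]2(C(=O)OCC=C)CC(C)=C1O[Si](C)(C)C(C)(C)C
F4 | step 6 | dibromocyclopropane: 8 with CBr2 in place of C9H2 | CC(C)[C@@H]1[C@@H]2CCC(=O)[C@@H]2C[C@@]3(C)C(Br)(Br)[C@@]13O[Si](C)(C)C(C)(C)C
F5 | step 6 | (1R,2R,6R)-9-bromo-8-methyl-1-(propan-2-yl)bicyclo[5.3.0]dec-8-ene-5,10-dione | CC(C)[C@@H]1[C@@H]2CCC(=O)[C@@H]2CC(C)=C(Br)C1=O
F6 | step 7 | cis-fused 8-(pinacolatoboryl)-8-methyl-1-(propan-2-yl)bicyclo[5.3.0]decane-5,10-dione (boron β) | CC(C)[C@@H]1[C@@H]2CCC(=O)[C@@H]2C[C@@](C)(B3OC(C)(C)C(C)(C)O3)CC1=O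
F7 | step 7 | trans-fused 8-(pinacolatoboryl)-8-methyl-1-(propan-2-yl)bicyclo[5.3.0]decane-5,10-dione (boron β, isopropyl β) | CC(C)[C@H]1[C@@H]2CCC(=O)[C@H]2C[C@@](C)(B3OC(C)(C)C(C)(C)O3)CC1=O
F8 | step 17 | bromohydrin of 25 (4-OH β, 5-Br α) | CC(C)[C@H]1[C@@H]2C[C@@](C)(O)[C@H](Br)[C@H]2C[C@@](C)(O)C[C@@H]1OC(=O)c1ccc(OC(C)=O)cc1
A1 | alternative 1 | cyclopentanone aldehyde precursor of the carbonyl-ene closure | CC(C)=C[C@@H]1C[C@H](C)C(=O)[C@H]1C[C@@](C)(O[Si](CC)(CC)CC)CC=O
A2 | alternative 1 | hydroazulenone with C10 alcohol and C1 isopropenyl group | CC(=C)[C@H]1[C@@H]2C[C@H](C)C(=O)[C@H]2C[C@@](C)(O[Si](CC)(CC)CC)C[C@@H]1O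
A3 | alternative 2 | cross-conjugated silyl dienone precursor of the Nazarov closure | CC(C)[C@H]1C=C(C(=O)/C(C)=C/[Si](C)(C)C)C[C@@](C)(O[Si](CC)(CC)CC)C[C@@H]1O[Si](C)(C)C(C)(C)C
A4 | alternative 2 | trans-fused hydroazulene 2-methylcyclopent-2-enone | CC(C)[C@H]1[C@@H]2C=C(C)C(=O)[C@H]2C[C@@](C)(O[Si](CC)(CC)CC)C[C@@H]1O[Si](C)(C)C(C)(C)C
A5 | alternative 3 | aldoxime precursor with 2-methylallyl side chain | CC(C)[C@H](C=NO)[C@@H]1C[C@H](C)C(=O)[C@H]1CC(C)=C
A6 | alternative 3 | nitrile oxide from A5 | CC(C)[C@H](C#[N+][O-])[C@@H]1C[C@H](C)C(=O)[C@H]1CC(C)=C
A7 | alternative 3 | isoxazoline-bridged hydroazulenone | CC(C)[C@H]1[C@@H]2C[C@H](C)C(=O)[C@H]2C[C@]3(C)CC1=NO3
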